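## The problem

Euchrenone a17 (18) is a (2S)-flavanone. A benzopyran-4-one (rings A and C) carries a 2,2-dimethylchroman-6-yl group as ring B at C2, a free hydroxyl at C7 and a prenyl group at C8, which lies between O1 and the C7 oxygen.

C2 is the only stereocentre. It is benzylic, α to O1 and β to the C4 carbonyl, and no second centre exists from which it could be relayed, so it has to be set by a catalyst. Once the ketone is present C2 is fragile: base expels the O1 phenoxide by β-elimination and the resulting open form recloses without control.

The prenyl group stands ortho to a phenol and closes a second chroman ring under strong acid. It is also an alkene that metathesis catalysts, hydrogenation and electrophiles will attack. The C2–O1 bond is the ether of an electron-rich benzylic carbinol and ionises under Lewis acids. Because C8 is flanked by two oxygen substituents, electrophilic prenylation of a 7-hydroxyflavanone would not be regioselective, and the position needs a handle placed at the outset.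

The feature that permits a metathesis closure is the C4 ketone next to the C3 methylene. The C3–C4 bond can be made as the double bond of a cyclic enol ether. C4 is bonded to C4a, ortho to the O1-bearing C8a, so an aryl methyl ketone ortho to a 1-arylallyl aryl ether holds both alkene partners once the ketone is enol-silylated.

## Retrosynthesis

**18 from 17 (two O–Si bonds).** The last operation removes two silyl groups from the 4-silyloxy-2H-chromene 17, which already contains every carbon of 18. The C7 phenol is released and protonation at C3 gives the C4 ketone. Keeping C4 as an enol ether until this point means C2 cannot be lost through ring opening and the allylic zinc reagent of the preceding step has no carbonyl to attack. The forward step must protonate the enolate faster than it can expel O1.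

**17 from 14 and 16 (C8–CH2 bond).** Cutting the bond between C8 and the prenyl methylene gives aryl bromide 14 and prenylzinc bromide 16, made from prenyl bromide 15. A prenyl group present before ring closure would offer the ruthenium carbene a competing seven-membered closure onto the allylic ether. Electrophilic prenylation after ring closure would give mixtures. Bromine is inert to the iridium, silyl triflate and ruthenium steps and comes with the starting material. The forward coupling has to join the unsubstituted terminus of the allyl metal to a bromide with two ortho oxygen substituents.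

**14 from 13 (C3=C4, ring C).** Cutting the C3=C4 bond of 14 opens ring C to the silyl enol ether 13, in which O1–C2 and the stereocentre are already present. The neighbouring cuts were weighed in detail (see the next section). O1–C2 by oxa-Michael addition leaves the stereocentre to an equilibrating ring closure, and C4–C4a by acylation needs an organolithium beside a β-aryloxy carbonyl group. The metathesis runs under neutral conditions, does not touch C2, and delivers C4 at the ketone oxidation level. The precursor is acyclic at ring C and is assembled from two simple aromatic pieces. The forward step needs a catalyst able to engage a 1,1-disubstituted, electron-rich alkene.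

**13 from 12 (O–Si bond).** Ketone 12 is the storable form of 13. The acetyl group can enolise on one side only, so no regiochemical question arises. The silylation must stay non-acidic because the C2–O bond of 12 ionises readily.

**12 from 10 and 7 (O1–C2 bond, stereocentre).** Cutting O1–C2 gives phenol 10 and the linear cinnamyl-type carbonate 7. An iridium-catalysed allylic etherification forms the branched ether and sets C2 in one step. The electron-rich aryl group that would make an SN2 inversion at this carbon unreliable instead helps the ionisation here. The forward reaction asks a hindered, acyl-stabilised aryloxide to attack the allyliridium intermediate at its substituted end.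

**10 from 9 and 8 (O–Si bond, then C4a–C4 bond).** Silyl ether 10 comes from diol 9 by silylation of the one hydroxyl that is not chelated to the acetyl group. Diol 9 comes from 2-bromoresorcinol 8 by C-acetylation, where both open activated positions are equivalent.

**7 from 6, 5, 4, and 4 from 1 and 2.** Carbonate 7 is the ester of allylic alcohol 6, obtained by reduction of cinnamate 5, the olefination product of aldehyde 4. Aldehyde 4 is disconnected at its chroman ring (C–C and C–O bonds) into 4-hydroxybenzaldehyde 1 and isoprene 2, through the ortho-prenyl phenol 3.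

## Roads not taken

**Alternative 1: ring A by photochemical benzannulation.** Ring A is taken apart at C8a–C8, C7–C6, C6–C5 and C4a–C8a into the diazo enone A1 and the siloxyalkyne A2.
- Forward step: irradiation turns A1 into a vinylketene (Wolff rearrangement). This adds A2 in a (2+2) step, the cyclobutenone opens, and a six-electron electrocyclisation gives phenol A3.
- Merits: the connectivity of the alkyne fixes the prenyl group at C8 and the silyloxy group at C7, and the acetyl group arrives masked as a ketal. No cross-coupling at a crowded position is needed; here this road is better than the chosen plan.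
- Weak points: it constructs a benzene ring that 2-bromoresorcinol 8 supplies ready-made. A1 and A2 each need several steps. The vinylketene has a prenyl alkene within reach. Ring C and C2 are still unmade at A3; they would come from condensation with aldehyde 4 and an enantioselective oxa-Michael closure, which works against the ring-opening equilibrium of flavanones.
- Comparison: the chosen plan needs the bromine placeholder and the late Negishi coupling, but it sets C2 by catalyst control before the ring exists and uses an aromatic starting material for ring A.

**Alternative 2: flavone by carbonylative three-component annulation.** Ring C is cut at C4a–C4, C4–C3 and O1–C2 into the iodophenol A4, carbon monoxide and the chromanyl alkyne A5.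
- Forward step: PdCl2(PPh3)2 and diethylamine effect carbonylative alkynylation and 6-endo oxa-Michael closure to flavone A6.
- Merits: this is the most convergent road, with three components in one step, robust achiral intermediates and no labile centre until late. In convergence and probably in step count to the bicyclic core it is as good as or better than the chosen plan.
- Weak points: the stereocentre would have to be created by enantioselective 1,4-reduction of a 2-arylchromone whose aryl group is electron-rich, in the presence of the prenyl alkene. That excludes ordinary hydrogenation and risks over-reduction at C4. 5-Exo closure to an aurone competes in the annulation. The methoxymethyl ether must be removed with acid next to an ortho-prenyl phenol. A4 needs its own regioselective synthesis.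
- Comparison: the chosen plan is longer in the linear sense, but C2 comes from an allylic substitution with a well-understood sense of induction, no alkene has to be reduced beside the prenyl group, and the final deprotection uses buffered fluoride.

**Alternative 3: ring C by cycloacylation at C4–C4a.** The C4–C4a bond is cut to give aryl bromide A7, which carries the complete O1–C2–C3 tether ending in an N-methoxy-N-methylamide.
- Forward step: tert-butyllithium exchanges the bromide and the aryllithium attacks the amide, giving the silyl-protected flavanone A8.
- Merits: the ketone is formed directly, the prenyl group is in place before cyclisation (no placeholder, no late coupling), and only a fluoride step separates A8 from 18. In these respects it is better than the chosen plan, and the step count is comparable.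
- Weak points: A7 contains a β-aryloxy amide. Deprotonation α to the amide by the alkyllithium expels the aryloxide and destroys C2, and the C2–H bond is itself benzylic and α to oxygen. The ether of A7 would have to be made from a doubly ortho-substituted phenol by inversion at an electron-rich benzylic carbinol, where ionisation and elimination compete.
- Comparison: the chosen plan closes the ring with a neutral catalyst and no base near the sensitive array, and makes the ether by a reaction that benefits from the electron-rich aryl group.

Key step: step 9

Assumption: the (Sa,S,S)-phosphoramidite is taken to give the (S)-ether 12, the usual sense of induction for oxygen nucleophiles with (E)-3-arylallyl carbonates; if a model run showed the opposite sense, the (Ra,R,R)-ligand would be used instead.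

## Route

Step 1
Reactants: 1 4-hydroxybenzaldehyde; 2 isoprene
Product: 4 2,2-dimethylchroman-6-carbaldehyde, via 4-hydroxy-3-prenylbenzaldehyde 3 (not isolated)
Conditions: 2 (2 equiv), 85% H3PO4, xylene, closed vessel, 35 °C then 60 °C
Reagents that add atoms: none
Why: Acid-catalysed Friedel–Crafts prenylation ortho to the hydroxyl (para is blocked by the formyl group) gives 3, whose phenol adds in Markovnikov fashion to the protonated alkene and closes the chroman; the one-pot chroman synthesis from phenols and isoprene is known, though slowed here by the formyl group.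

Step 2
Reactants: 4 2,2-dimethylchroman-6-carbaldehyde
Product: 5 ethyl (E)-3-(2,2-dimethylchroman-6-yl)acrylate
Conditions: Ph3P=CHCO2Et, toluene, 90 °C
Reagents that add atoms: ethyl (triphenylphosphoranylidene)acetate, CCOC(=O)C=P(c1ccccc1)(c1ccccc1)c1ccccc1
Why: Wittig olefination with a stabilised ylide, which gives the (E)-cinnamate from aromatic aldehydes; the chroman ether is inert.

Step 3
Reactants: 5 ethyl (E)-3-(2,2-dimethylchroman-6-yl)acrylate
Product: 6 (E)-3-(2,2-dimethylchroman-6-yl)prop-2-en-1-ol
Conditions: i-Bu2AlH (2.5 equiv), CH2Cl2, −78 → 0 °C
Reagents that add atoms: none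
Why: 1,2-Reduction of an α,β-unsaturated ester to the allylic alcohol by diisobutylaluminium hydride, which leaves the alkene and its geometry alone.

Step 4
Reactants: 6 (E)-3-(2,2-dimethylchroman-6-yl)prop-2-en-1-ol
Product: 7 (E)-3-(2,2-dimethylchroman-6-yl)allyl methyl carbonate
Conditions: ClCO2Me, pyridine, CH2Cl2, 0 °C
Reagents that add atoms: methyl chloroformate, COC(=O)Cl
Why: Acylation of a primary allylic alcohol with a chloroformate; the methyl carbonate is the usual leaving group for iridium-catalysed allylic substitution and is purified on base-washed silica because the electron-rich cinnamyl system ionises easily.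

Step 5
Reactants: 8 2-bromoresorcinol
Product: 9 1-(3-bromo-2,4-dihydroxyphenyl)ethanone
Conditions: AcOH, BF3·OEt2, 90 °C; aqueous work-up
Reagents that add atoms: acetic acid, CC(=O)O
Why: Friedel–Crafts (Nencki-type) C-acylation of a resorcinol; the two open positions ortho/para to the hydroxyls are equivalent, so a single ketone forms, held as its boron chelate until work-up, and the bromine is not disturbed.

Step 6
Reactants: 9 1-(3-bromo-2,4-dihydroxyphenyl)ethanone
Product: 10 1-[3-bromo-2-hydroxy-4-(triisopropylsilyloxy)phenyl]ethanone
Conditions: i-Pr3SiCl (1.05 equiv), imidazole, CH2Cl2, 0 °C → rt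
Reagents that add atoms: chlorotriisopropylsilane, CC(C)[Si](Cl)(C(C)C)C(C)C
Why: Selective silylation of the free C4 hydroxyl; the C2 hydroxyl is hydrogen-bonded to the acetyl oxygen and flanked on both sides, so it remains free for the etherification.

Step 7
Reactants: 10 1-[3-bromo-2-hydroxy-4-(triisopropylsilyloxy)phenyl]ethanone; 7 (E)-3-(2,2-dimethylchroman-6-yl)allyl methyl carbonate
Product: 12 1-[3-bromo-2-{[(1S)-1-(2,2-dimethylchroman-6-yl)prop-2-en-1-yl]oxy}-4-(triisopropylsilyloxy)phenyl]ethanone, via sodium aryloxide 11 (not isolated)
Conditions: NaH (1.0 equiv), THF, 0 °C; then 7 (1.3 equiv), [Ir(cod)Cl]2 (2 mol %), (Sa,S,S)-O,O'-(1,1'-binaphthyl-2,2'-diyl)-N,N-bis(1-phenylethyl)phosphoramidite (4 mol %, catalyst pre-activated with n-PrNH2), THF, 25–40 °C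
Reagents that add atoms: none
Why: Iridium-catalysed asymmetric allylic etherification of an alkali aryloxide: the cyclometalated iridium phosphoramidite complex ionises 7 with loss of CO2 and methoxide, and the aryloxide attacks the aryl-bearing allyl terminus to give the branched ether. The C2 stereocentre is set by the chiral ligand (catalyst control), and the reaction is stopped at full conversion because the product ether can re-ionise.

Step 8
Reactants: 12 1-[3-bromo-2-{[(1S)-1-(2,2-dimethylchroman-6-yl)prop-2-en-1-yl]oxy}-4-(triisopropylsilyloxy)phenyl]ethanone
Product: 13 tert-butyldimethylsilyl enol ether of 12, tert-butyl({1-[3-bromo-2-{[(1S)-1-(2,2-dimethylchroman-6-yl)prop-2-en-1-yl]oxy}-4-(triisopropylsilyloxy)phenyl]vinyl}oxy)dimethylsilane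
Conditions: t-BuMe2SiOTf (1.3 equiv), Et3N (3 equiv), CH2Cl2, 0 °C; base-washed silica
Reagents that add atoms: tert-butyldimethylsilyl trifluoromethanesulfonate, CC(C)(C)[Si](C)(C)OS(=O)(=O)C(F)(F)F
Why: Soft enolisation of a methyl ketone with a silyl triflate and triethylamine; only one enol ether is possible, and the excess amine keeps the medium non-acidic for the ionisable C2–O bond.

Step 9
Reactants: 13 tert-butyldimethylsilyl enol ether of 12
Product: 14 (S)-8-bromo-4-(tert-butyldimethylsilyloxy)-2-(2,2-dimethylchroman-6-yl)-7-(triisopropylsilyloxy)-2H-chromene
Conditions: (H2IMes)Cl2Ru(=CH-C6H4-2-O-i-Pr) (second-generation Hoveyda–Grubbs catalyst, 10 mol %), 1,4-benzoquinone (20 mol %), toluene (0.01 M), 80 °C, argon sparge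
Reagents that add atoms: none
Why: Ring-closing metathesis of an olefinic silyl enol ether, a known way to cyclic silyl enol ethers including 4-silyloxy-2H-chromenes. The ruthenium alkylidene should form first at the monosubstituted vinyl group on C2, the only unhindered alkene. It then adds across the 1,1-disubstituted enol ether in a [2+2] step, and cycloreversion of the ruthenacyclobutane expels ethylene and closes ring C as a six-membered ring with an endocyclic C3=C4 bond. No stereocentre is formed, and C2 is carried through untouched because the conditions are neutral and the centre belongs to neither reacting alkene. The only selectivity needed is chemoselectivity, which is secured by the substrate having just two alkenes: C8 carries bromine instead of prenyl, so no seven-membered closure is available. High dilution disfavours dimerisation at the vinyl group, and benzoquinone suppresses hydride-mediated migration of the allylic double bond. The enol ether carbon arrives at the ketone oxidation level needed for C4.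

Step 10
Reactants: 14 (S)-8-bromo-4-(tert-butyldimethylsilyloxy)-2-(2,2-dimethylchroman-6-yl)-7-(triisopropylsilyloxy)-2H-chromene; 15 prenyl bromide
Product: 17 (S)-4-(tert-butyldimethylsilyloxy)-2-(2,2-dimethylchroman-6-yl)-8-(3-methylbut-2-en-1-yl)-7-(triisopropylsilyloxy)-2H-chromene, via prenylzinc bromide 16 (not isolated)
Conditions: 15, Zn dust, LiCl, THF, 0 °C → rt; then 14, Pd(OAc)2 (4 mol %), 2-dicyclohexylphosphino-2',6'-bis(dimethylamino)biphenyl (8 mol %), THF, rt
Reagents that add atoms: none
Why: Negishi coupling of an allylic zinc halide with an aryl bromide; with the biaryl dialkylphosphine ligand the coupling is linear-selective and gives the 3-methylbut-2-enyl arene instead of the 1,1-dimethylallyl isomer. C4 is masked as the silyl enol ether, so the allylzinc, which would add to a free ketone, finds no electrophile. Oxidative addition into C8–Br should outrun ionisation of the allylic C2–O1 bond because the adjacent alkene is a trisubstituted, electron-rich enol ether.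

Step 11
Reactants: 17 (S)-4-(tert-butyldimethylsilyloxy)-2-(2,2-dimethylchroman-6-yl)-8-(3-methylbut-2-en-1-yl)-7-(triisopropylsilyloxy)-2H-chromene
Product: 18 euchrenone a17, (2S)-7-hydroxy-2-(2,2-dimethylchroman-6-yl)-8-(3-methylbut-2-en-1-yl)chroman-4-one
Conditions: n-Bu4NF (2.5 equiv), AcOH (2.5 equiv), THF, 0 °C → rt
Reagents that add atoms: none
Why: Fluoride cleaves the aryl silyl ether and the silyl enol ether, and acetic acid protonates the enolate at C3 at once to give the C4 ketone before O1 can be expelled, which closes the ring-opening path to racemisation. No acid strong enough to cyclise the ortho-prenyl phenol is present.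

## Compound list

1 | 4-hydroxybenzaldehyde | O=Cc1ccc(O)cc1 | starting material
2 | isoprene | C=CC(C)=C | starting material
3 | 4-hydroxy-3-(3-methylbut-2-en-1-yl)benzaldehyde | CC(C)=CCc1cc(C=O)ccc1O | intermediate
4 | 2,2-dimethylchroman-6-carbaldehyde | O=Cc1ccc2c(c1)CCC(C)(C)O2 | intermediate
5 | ethyl (E)-3-(2,2-dimethylchroman-6-yl)acrylate | CCOC(=O)/C=C/c1ccc2c(c1)CCC(C)(C)O2 | intermediate
6 | (E)-3-(2,2-dimethylchroman-6-yl)prop-2-en-1-ol | OC/C=C/c1ccc2c(c1)CCC(C)(C)O2 | intermediate
7 | (E)-3-(2,2-dimethylchroman-6-yl)allyl methyl carbonate | COC(=O)OC/C=C/c1ccc2c(c1)CCC(C)(C)O2 | intermediate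
8 | 2-bromoresorcinol | Oc1cccc(O)c1Br | starting material
9 | 1-(3-bromo-2,4-dihydroxyphenyl)ethanone | CC(=O)c1ccc(O)c(Br)c1O | intermediate
10 | 1-[3-bromo-2-hydroxy-4-(triisopropylsilyloxy)phenyl]ethanone | CC(=O)c1ccc(O[Si](C(C)C)(C(C)C)C(C)C)c(Br)c1O | intermediate
11 | sodium 6-acetyl-2-bromo-3-(triisopropylsilyloxy)phenoxide | CC(=O)c1ccc(O[Si](C(C)C)(C(C)C)C(C)C)c(Br)c1[O-].[Na+] | intermediate
12 | 1-[3-bromo-2-{[(1S)-1-(2,2-dimethylchroman-6-yl)prop-2-en-1-yl]oxy}-4-(triisopropylsilyloxy)phenyl]ethanone | CC(=O)c1ccc(O[Si](C(C)C)(C(C)C)C(C)C)c(Br)c1O[C@H](c1ccc2c(c1)CCC(C)(C)O2)C=C | intermediate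
13 | tert-butyl({1-[3-bromo-2-{[(1S)-1-(2,2-dimethylchroman-6-yl)prop-2-en-1-yl]oxy}-4-(triisopropylsilyloxy)phenyl]vinyl}oxy)dimethylsilane | C=C(O[Si](C)(C)C(C)(C)C)c1ccc(O[Si](C(C)C)(C(C)C)C(C)C)c(Br)c1O[C@H](c1ccc2c(c1)CCC(C)(C)O2)C=C | intermediate
14 | (S)-8-bromo-4-(tert-butyldimethylsilyloxy)-2-(2,2-dimethylchroman-6-yl)-7-(triisopropylsilyloxy)-2H-chromene | Brc1c(O[Si](C(C)C)(C(C)C)C(C)C)ccc2c1O[C@H](c1ccc3c(c1)CCC(C)(C)O3)C=C2O[Si](C)(C)C(C)(C)C | intermediate
15 | prenyl bromide (1-bromo-3-methylbut-2-ene) | CC(C)=CCBr | starting material
16 | prenylzinc bromide | CC(C)=CC[Zn]Br | intermediate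
17 | (S)-4-(tert-butyldimethylsilyloxy)-2-(2,2-dimethylchroman-6-yl)-8-(3-methylbut-2-en-1-yl)-7-(triisopropylsilyloxy)-2H-chromene | CC(C)=CCc1c(O[Si](C(C)C)(C(C)C)C(C)C)ccc2c1O[C@H](c1ccc3c(c1)CCC(C)(C)O3)C=C2O[Si](C)(C)C(C)(C)C | intermediate
18 | euchrenone a17, (2S)-7-hydroxy-2-(2,2-dimethylchroman-6-yl)-8-(3-methylbut-2-en-1-yl)chroman-4-one | CC(C)=CCc1c(O)ccc2c1O[C@H](c1ccc3c(c1)CCC(C)(C)O3)CC2=O | target

## Step count and least certain steps

Total: 11 steps. Longest linear sequence: 9 steps (steps 1–4 and 7–11, from 4-hydroxybenzaldehyde); the ring A branch (steps 5 and 6) joins at step 7.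

**Step 9 (key step).**
- What may go wrong: the hindered, electron-rich 1,1-disubstituted enol ether may be engaged too slowly. The alkylidene formed at the vinyl group is then consumed by intermolecular dimerisation or by hydride-mediated migration of the allylic double bond, and prolonged heating may strip the silyl enol ether.
- Fallback (from 12, rejoining at 14): the C3–C4 bond is still closed by metathesis, but between two ordinary alkenes, and the C4 oxygen is added afterwards.
  - NaBH4 in methanol reduces 12 to 1-[3-bromo-2-{[(1S)-1-(2,2-dimethylchroman-6-yl)prop-2-en-1-yl]oxy}-4-(triisopropylsilyloxy)phenyl]ethanol F1.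
  - The Burgess reagent dehydrates this to the styrene {2-bromo-3-{[(1S)-1-(2,2-dimethylchroman-6-yl)prop-2-en-1-yl]oxy}-4-vinylphenoxy}triisopropylsilane F2.
  - Diene ring-closing metathesis with (H2IMes)(PCy3)Cl2Ru=CHPh (second-generation Grubbs catalyst) gives (S)-8-bromo-2-(2,2-dimethylchroman-6-yl)-7-(triisopropylsilyloxy)-2H-chromene F3.
  - Mukaiyama hydration (Co(acac)2, PhSiH3, O2) places oxygen at the benzylic C4 and gives (2S)-8-bromo-2-(2,2-dimethylchroman-6-yl)-7-(triisopropylsilyloxy)chroman-4-ol F4.
  - Dess–Martin oxidation gives (S)-8-bromo-2-(2,2-dimethylchroman-6-yl)-7-(triisopropylsilyloxy)chroman-4-one F5.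
  - Enol silylation as in step 8 converts F5 into 14.

**Step 7.**
- What may go wrong: the doubly ortho-substituted, acyl-stabilised aryloxide may attack the allyliridium intermediate slowly. The product ether, which combines a good leaving group with an electron-rich allyl unit, may re-ionise, eroding both branched selectivity and enantiomeric purity.
- Fallback (from 4 and 10, rejoining at 12): the stereocentre is made first as a carbinol and the ether is formed with inversion.
  - Vinylmagnesium bromide adds to 4 to give racemic 1-(2,2-dimethylchroman-6-yl)prop-2-en-1-ol F6.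
  - Lipase B from Candida antarctica with vinyl acetate is expected to acylate the (R)-enantiomer (aryl as the large group), giving (R)-1-(2,2-dimethylchroman-6-yl)allyl acetate F7, which is separated from the unreacted (S)-alcohol.
  - K2CO3 in methanol releases (R)-1-(2,2-dimethylchroman-6-yl)prop-2-en-1-ol F8.
  - A Mitsunobu reaction of F8 with 10 (PPh3, diisopropyl azodicarboxylate, toluene, −20 °C) gives 12 with inversion; the low temperature and non-polar solvent are meant to hold back ionisation of the activated carbinol.

**Step 10.**
- What may go wrong: oxidative addition or transmetalation may be slow at a bromide flanked by the triisopropylsilyloxy group and O1, leading to protodebromination. Coupling may occur at the substituted allyl terminus. Zerovalent palladium may ionise the allylic C2–O1 bond. The enol ether may be lost early, followed by addition of the allylzinc to the ketone.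
- Fallback (from 14, rejoining at 18): the coupling is moved to the ketone stage with a reagent that tolerates ketones, and the prenyl group is built in two stages.
  - Oxalic acid in wet THF hydrolyses 14 to the bromo ketone F5 described above.
  - Stille coupling with allyltributylstannane and Pd(PPh3)4 in toluene at 100 °C gives (S)-8-allyl-2-(2,2-dimethylchroman-6-yl)-7-(triisopropylsilyloxy)chroman-4-one F9, with no regiochemical ambiguity.
  - Buffered fluoride as in step 11 gives (S)-8-allyl-7-hydroxy-2-(2,2-dimethylchroman-6-yl)chroman-4-one F10.
  - Cross-metathesis with excess 2-methyl-2-butene and (H2IMes)(PCy3)Cl2Ru=CHPh converts the allyl group into prenyl and gives 18.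

**Step 1.**
- What may go wrong: the formyl group deactivates the phenol, so ring alkylation may be slow compared with oligomerisation of isoprene, and a second prenylation can follow.
- Fallback (from 1 and 15, rejoining at 4): the potassium phenoxide of 1 is C-alkylated with prenyl bromide 15 in aqueous KOH to give 3, which is isolated this time. A sulfonic acid resin in toluene at 80 °C then closes the chroman ring to 4.

## Further compounds

F1 | step 9 | 1-[3-bromo-2-{[(1S)-1-(2,2-dimethylchroman-6-yl)prop-2-en-1-yl]oxy}-4-(triisopropylsilyloxy)phenyl]ethanol (both carbinol epimers) | CC(O)c1ccc(O[Si](C(C)C)(C(C)C)C(C)C)c(Br)c1O[C@H](c1ccc2c(c1)CCC(C)(C)O2)C=C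
F2 | step 9 | {2-bromo-3-{[(1S)-1-(2,2-dimethylchroman-6-yl)prop-2-en-1-yl]oxy}-4-vinylphenoxy}triisopropylsilane | C=Cc1ccc(O[Si](C(C)C)(C(C)C)C(C)C)c(Br)c1O[C@H](c1ccc2c(c1)CCC(C)(C)O2)C=C
F3 | step 9 | (S)-8-bromo-2-(2,2-dimethylchroman-6-yl)-7-(triisopropylsilyloxy)-2H-chromene | Brc1c(O[Si](C(C)C)(C(C)C)C(C)C)ccc2c1O[C@H](c1ccc3c(c1)CCC(C)(C)O3)C=C2
F4 | step 9 | (2S)-8-bromo-2-(2,2-dimethylchroman-6-yl)-7-(triisopropylsilyloxy)chroman-4-ol (both C4 epimers) | Brc1c(O[Si](C(C)C)(C(C)C)C(C)C)ccc2c1O[C@H](c1ccc3c(c1)CCC(C)(C)O3)CC2O
F5 | step 9 | (S)-8-bromo-2-(2,2-dimethylchroman-6-yl)-7-(triisopropylsilyloxy)chroman-4-one | Brc1c(O[Si](C(C)C)(C(C)C)C(C)C)ccc2c1O[C@H](c1ccc3c(c1)CCC(C)(C)O3)CC2=O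
F6 | step 7 | racemic 1-(2,2-dimethylchroman-6-yl)prop-2-en-1-ol | C=CC(O)c1ccc2c(c1)CCC(C)(C)O2
F7 | step 7 | (R)-1-(2,2-dimethylchroman-6-yl)allyl acetate | CC(=O)O[C@@H](c1ccc2c(c1)CCC(C)(C)O2)C=C
F8 | step 7 | (R)-1-(2,2-dimethylchroman-6-yl)prop-2-en-1-ol | O[C@@H](c1ccc2c(c1)CCC(C)(C)O2)C=C
F9 | step 10 | (S)-8-allyl-2-(2,2-dimethylchroman-6-yl)-7-(triisopropylsilyloxy)chroman-4-one | C=CCc1c(O[Si](C(C)C)(C(C)C)C(C)C)ccc2c1O[C@H](c1ccc3c(c1)CCC(C)(C)O3)CC2=O
F10 | step 10 | (S)-8-allyl-7-hydroxy-2-(2,2-dimethylchroman-6-yl)chroman-4-one | C=CCc1c(O)ccc2c1O[C@H](c1ccc3c(c1)CCC(C)(C)O3)CC2=O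
F0 | step 1 | none | none
A1 | alternative 1 | (E)-1-diazo-4-(2-methyl-1,3-dioxolan-2-yl)but-3-en-2-one | [N-]=[N+]=CC(=O)/C=C/C1(C)OCCO1
A2 | alternative 1 | triisopropyl[(5-methylhex-4-en-1-yn-1-yl)oxy]silane | CC(C)=CCC#CO[Si](C(C)C)(C(C)C)C(C)C
A3 | alternative 1 | 6-(2-methyl-1,3-dioxolan-2-yl)-2-(3-methylbut-2-en-1-yl)-3-(triisopropylsilyloxy)phenol | CC(C)=CCc1c(O[Si](C(C)C)(C(C)C)C(C)C)ccc(C2(C)OCCO2)c1O
A4 | alternative 2 | 6-iodo-3-(methoxymethoxy)-2-(3-methylbut-2-en-1-yl)phenol | CC(C)=CCc1c(OCOC)ccc(I)c1O
A5 | alternative 2 | 6-ethynyl-2,2-dimethylchroman | C#Cc1ccc2c(c1)CCC(C)(C)O2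
A6 | alternative 2 | 7-(methoxymethoxy)-8-(3-methylbut-2-en-1-yl)-2-(2,2-dimethylchroman-6-yl)chromen-4-one | CC(C)=CCc1c(OCOC)ccc2c1OC(c1ccc3c(c1)CCC(C)(C)O3)=CC2=O
A7 | alternative 3 | (S)-3-[2-bromo-6-(3-methylbut-2-en-1-yl)-5-(triisopropylsilyloxy)phenoxy]-3-(2,2-dimethylchroman-6-yl)-N-methoxy-N-methylpropanamide | CC(C)=CCc1c(O[Si](C(C)C)(C(C)C)C(C)C)ccc(Br)c1O[C@H](c1ccc2c(c1)CCC(C)(C)O2)CC(=O)N(C)OC
A8 | alternative 3 | (S)-8-(3-methylbut-2-en-1-yl)-2-(2,2-dimethylchroman-6-yl)-7-(triisopropylsilyloxy)chroman-4-one | CC(C)=CCc1c(O[Si](C(C)C)(C(C)C)C(C)C)ccc2c1O[C@H](c1ccc3c(c1)CCC(C)(C)O3)CC2=O
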